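A direct plan would O-methylate 3,5-dibromo-4-hydroxybenzaldehyde A1 to 3,5-dibromo-4-methoxybenzaldehyde A2 and condense A2 with ethyl azidoacetate A3 to ethyl (Z)-2-azido-3-(3,5-dibromo-4-methoxyphenyl)acrylate A4.
Hemetsberger–Knittel thermolysis of A4 would then close the pyrrole ring at N1–C7a to ethyl 5,7-dibromo-6-methoxy-1H-indole-2-carboxylate A5; saponification of A5 to 5,7-dibromo-6-methoxy-1H-indole-2-carboxylic acid A6, Cu/quinoline decarboxylation of A6 to 5,7-dibromo-6-methoxy-1H-indole A7 and NBS bromination of A7 at C3 would finish the target.
Weak, the removal of the C2 carboxyl group: the ester of A5 only serves the azide condensation, and taking it off costs a saponification and a decarboxylation of A6 near 210 °C over Cu powder, with two aryl bromides at risk of hydrodebromination and Ullmann coupling, while nothing is built.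
Weak, the azide-based ring construction: the low-molecular, explosive azide A3 is made, used in fourfold excess in a base-sensitive condensation, and the vinyl azide A4 is thermolysed at high dilution, which limits scale.
Weak, the separate bromination at the end: the acid- and light-sensitive free indole A7 must be isolated before an electrophilic step that can run on to C2, after six linear steps for a nine-carbon skeleton.

**Retrosynthetic overview**
The pyrrole ring (ring B) would be closed at carbon: the C2–C3 bond forms by attack of a benzylic carbanion (future C3) on the isocyanide carbon (future C2) of a fully substituted o-tolyl isocyanide, and the C3–Br bond is made on the resulting indolyl anion in the same flask.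
Feature used: on ring A the nitrogen at C7a and the methoxy group at C6 are meta to each other, so C5 and C7 are activated by both; the third activated position, C3a, is the one that bears carbon, and as a methyl group this carbon blocks C3a during bromination and later becomes C3.
Ring order: ring A is purchased as 5-methoxy-2-methylaniline and takes up Br at C5 and C7 in the first step; ring B is closed last.
By design there is no ester to attach and remove, no azide, no Cu at 210 °C and no isolated indole before the target; four steps.

Key step: step 4

Remark on the chemistry: the target is achiral, so no step has to set a stereocentre; 5-methoxy-2-methylaniline is taken as a commercial starting material.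

Step 1
Reactants: 1 5-methoxy-2-methylaniline
Product: 2 2,4-dibromo-3-methoxy-6-methylaniline
Conditions: NBS (2.05 equiv), MeCN, 0 °C → rt, dark
Reagents that add atoms: N-bromosuccinimide, O=C1CCC(=O)N1Br
Why: Electrophilic aromatic substitution should stop cleanly at the dibromide, because the two free positions para and ortho to NH2 are both ortho to OMe, the third ortho/para site is blocked by the methyl group, and the last ring C–H is meta to both donors.

Step 2
Reactants: 2 2,4-dibromo-3-methoxy-6-methylaniline
Product: 3 N-(2,4-dibromo-3-methoxy-6-methylphenyl)formamide
Conditions: HCO2H/Ac2O (premixed, 55 °C, 2 h), THF, 0 °C → rt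
Reagents that add atoms: acetic formic anhydride (made from formic acid and acetic anhydride), CC(=O)OC=O
Why: N-Formylation by nucleophilic acyl substitution at the formyl carbon of the mixed anhydride, a reagent reactive enough for an aniline that is flanked by Br and CH3 and deactivated by two bromine atoms.

Step 3
Reactants: 3 N-(2,4-dibromo-3-methoxy-6-methylphenyl)formamide
Product: 4 1,3-dibromo-4-isocyano-2-methoxy-5-methylbenzene
Conditions: POCl3 (1.2 equiv), Et3N (3 equiv), CH2Cl2, −10 → 0 °C; aq Na2CO3
Reagents that add atoms: none
Why: Dehydration of a formamide to an isocyanide (Ugi protocol) through O-phosphorylation and base-induced α-elimination; the two ortho substituents shield the isocyanide carbon, and hindered aryl isocyanides of this kind should be stable enough to isolate.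

Step 4
Reactants: 4 1,3-dibromo-4-isocyano-2-methoxy-5-methylbenzene
Product: 7 3,5,7-tribromo-6-methoxy-1H-indole, via benzyllithium 5 (not isolated), via lithium indol-1-ide 6 (not isolated)
Conditions: LiN(iPr)2 (2.2 equiv), diglyme, −78 °C, then → 0 °C; −78 °C, t-BuOH (1.2 equiv), then NBS (1.0 equiv, THF), −78 → −20 °C; aq NH4Cl/Na2S2O3; crystallisation
Reagents that add atoms: N-bromosuccinimide, O=C1CCC(=O)N1Br
Why: LiN(iPr)2 should remove a proton from the methyl group, which is acidified by the ortho isocyano group and the two meta bromine atoms, to give benzyllithium 5; on warming, the carbanion (future C3) adds to the isocyanide carbon (future C2) and a proton shift from C3 to C2 gives the aromatic N-lithio indole 6. The closest known reaction type is the Ito–Saegusa indole synthesis from o-tolyl isocyanides, followed by the standard C3 halogenation of an indolyl anion. Ring B is closed at the C2–C3 bond by a 5-endo-dig anionic α-addition to the isocyanide, driven by aromatisation; no stereocentre is formed. The step needs benzylic and not aryl deprotonation and must leave both C–Br bonds alone: an amide base does not undergo bromine–lithium exchange, and at −78 °C the C–H next to the isocyanide should be removed faster than the single ring C–H next to bromine. It also needs bromination at C3 only: surplus amide base is first destroyed with t-BuOH, which cannot protonate 6; the ambident anion 6 reacts with soft electrophiles at C3, C5 and C7 are occupied, and one equivalent of NBS at low temperature limits a second bromine transfer to C2.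

**Compound list**
1 | 5-methoxy-2-methylaniline | Cc1ccc(OC)cc1N | starting material
2 | 2,4-dibromo-3-methoxy-6-methylaniline | Cc1cc(Br)c(OC)c(Br)c1N | intermediate
3 | N-(2,4-dibromo-3-methoxy-6-methylphenyl)formamide | Cc1cc(Br)c(OC)c(Br)c1NC=O | intermediate
4 | 1,3-dibromo-4-isocyano-2-methoxy-5-methylbenzene | Cc1cc(Br)c(OC)c(Br)c1[N+]#[C-] | intermediate
5 | [(3,5-dibromo-2-isocyano-4-methoxyphenyl)methyl]lithium (not isolated) | [Li]Cc1cc(Br)c(OC)c(Br)c1[N+]#[C-] | intermediate
6 | lithium 5,7-dibromo-6-methoxyindol-1-ide (not isolated) | [Li]n1ccc2cc(Br)c(OC)c(Br)c12 | intermediate
7 | 3,5,7-tribromo-6-methoxy-1H-indole | COc1c(Br)cc2c(Br)c[nH]c2c1Br | target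

Total step count: 4
Longest linear sequence: 4

**Steps most likely to fail**

Step 4: deprotonation of the ring C–H next to bromine (followed by loss of LiBr to an aryne or by bromine migration) may compete with benzylic deprotonation, or a second bromine may be transferred to C2 of the product anion. The fallback gives up the anionic C2–C3 closure and closes ring B at nitrogen by a Leimgruber–Batcho sequence that needs no organolithium base on the open-chain precursor. It sets out from aniline 2, which NaBO3·4H2O in AcOH at 55 °C should oxidise to 1,3-dibromo-2-methoxy-5-methyl-4-nitrobenzene F1. Condensation with N,N-dimethylformamide dimethyl acetal in DMF at 110 °C should give (E)-2-(3,5-dibromo-4-methoxy-2-nitrophenyl)-N,N-dimethylethen-1-amine F2. Reduction with Fe powder in AcOH/EtOH at 80 °C, conditions that spare aryl bromides, should give 5,7-dibromo-6-methoxy-1H-indole F3. LiN(SiMe3)2 (1.0 equiv, THF, −78 °C) would convert F3 into lithium indolide 6, where the fallback comes back to the route for the bromination with NBS.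

Step 3: the dehydration may stall, or the isocyanide may be hydrated back or oligomerise under the acidic by-products during work-up. The fallback changes the way the isocyanide carbon is brought in. It sets out from aniline 2 and uses the Hofmann carbylamine reaction (CHCl3, 50% aq NaOH, BnEt3NCl, CH2Cl2, 40 °C), in which dichlorocarbene adds to the amine nitrogen and two losses of HCl give the isocyanide under basic conditions throughout. It comes back to the route at 4 and makes no new compound.

Step 2: acylation of the aniline nitrogen, which is flanked by Br and CH3 and made poorly nucleophilic by two bromine atoms, may be slow or incomplete. The fallback forms the N–CHO bond before the ring is crowded. It sets out from 1, whose unhindered nitrogen should be formylated readily (HCO2H, toluene, reflux, water separator) to N-(5-methoxy-2-methylphenyl)formamide F4. F4 would then be dibrominated (Br2, AcOH, NaOAc, rt) at the same two positions, para and ortho to the formamido group and both ortho to OMe, which gives formamide 3, where the fallback comes back to the route.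

**Further compounds**
F1 | step 4 | 1,3-dibromo-2-methoxy-5-methyl-4-nitrobenzene | Cc1cc(Br)c(OC)c(Br)c1[N+](=O)[O-]
F2 | step 4 | (E)-2-(3,5-dibromo-4-methoxy-2-nitrophenyl)-N,N-dimethylethen-1-amine | CN(C)/C=C/c1cc(Br)c(OC)c(Br)c1[N+](=O)[O-]
F3 | step 4 | 5,7-dibromo-6-methoxy-1H-indole | COc1c(Br)cc2cc[nH]c2c1Br
F0 | step 3 | none | none
F4 | step 2 | N-(5-methoxy-2-methylphenyl)formamide | Cc1ccc(OC)cc1NC=O
A1 | direct plan | 3,5-dibromo-4-hydroxybenzaldehyde | O=Cc1cc(Br)c(O)c(Br)c1
A2 | direct plan | 3,5-dibromo-4-methoxybenzaldehyde | COc1c(Br)cc(C=O)cc1Br
A3 | direct plan | ethyl azidoacetate | CCOC(=O)CN=[N+]=[N-]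
A4 | direct plan | ethyl (Z)-2-azido-3-(3,5-dibromo-4-methoxyphenyl)acrylate | CCOC(=O)/C(N=[N+]=[N-])=C/c1cc(Br)c(OC)c(Br)c1
A5 | direct plan | ethyl 5,7-dibromo-6-methoxy-1H-indole-2-carboxylate | CCOC(=O)c1cc2cc(Br)c(OC)c(Br)c2[nH]1
A6 | direct plan | 5,7-dibromo-6-methoxy-1H-indole-2-carboxylic acid | OC(=O)c1cc2cc(Br)c(OC)c(Br)c2[nH]1
A7 | direct plan | 5,7-dibromo-6-methoxy-1H-indole | COc1c(Br)cc2cc[nH]c2c1Br
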